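**Plan**
1. Cuts: in the heterocyclic ring (O1–C2–C3–C4–C4a–C8a) two bonds are cut together, O1–C8a and C4–C4a. Ring A leaves as 3,5-dimethoxybenzyne (C8a≡C4a), and O1–C2–C3–C4 closes on itself (O1–C4) as a four-membered (S)-4-aryl-β-lactone.
2. Enabling feature: C8a and C4a are neighbouring carbons of ring A. One carries a nucleophile-derived atom (O1), the other an electrophile-derived atom (acyl C4), and the 5-OMe sits next to C4a. This is the pattern of a 1,2-addition to a 3-alkoxyaryne, which takes the nucleophile at the remote carbon.
3. Ring A branch: 3,5-dimethoxyphenol is brominated, O-silylated, then taken through retro-Brook shift and triflation to the silylaryl triflate.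
4. Lactone branch: 2',3',4'-trimethoxyacetophenone is taken through Claisen condensation, asymmetric transfer hydrogenation, saponification and β-lactonisation, so the four-membered ring is made first.
5. Union: fluoride-triggered insertion of the aryne into the acyl C–O bond expands the four-membered ring to the six-membered pyranone and gives the target directly, without protecting groups.
6. Stereochemistry: the only stereocentre, C2 (S), comes from the transfer hydrogenation, and its C–O bond is never broken afterwards.

Key step: step 8

Assumption: the stereocentre of the given SMILES is read as (2S) (O1 > C1' > C3 > H). Compounds 1 and 7 are taken as commercial.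

Step 1
Reactants: 1 3,5-dimethoxyphenol
Product: 2 2-bromo-3,5-dimethoxyphenol
Conditions: NBS (1.0 equiv), CH2Cl2, −78 °C → 0 °C
Reagents that add atoms: N-bromosuccinimide, O=C1CCC(=O)N1Br
Why: Electrophilic aromatic bromination; C2 (ortho to OH, para to the 5-OMe, two equivalent sites) is less crowded than C4 between two methoxy groups, and one equivalent of NBS at low temperature should stop the reaction at the monobromide.

Step 2
Reactants: 2 2-bromo-3,5-dimethoxyphenol
Product: 3 (2-bromo-3,5-dimethoxyphenoxy)trimethylsilane
Conditions: HMDS (0.6 equiv), THF, 70 °C; volatiles removed in vacuo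
Reagents that add atoms: hexamethyldisilazane, C[Si](C)(C)N[Si](C)(C)C
Why: O-silylation of a phenol with HMDS, driven by loss of ammonia, places the silyl group on oxygen for the migration in step 3.

Step 3
Reactants: 3 (2-bromo-3,5-dimethoxyphenoxy)trimethylsilane
Product: 6 3,5-dimethoxy-2-(trimethylsilyl)phenyl trifluoromethanesulfonate, via aryllithium 4 (not isolated), via lithium phenoxide 5 (not isolated)
Conditions: n-BuLi (1.1 equiv), THF, −78 °C; then Tf2O (1.2 equiv), −78 °C → 0 °C
Reagents that add atoms: trifluoromethanesulfonic anhydride, O=S(=O)(OS(=O)(=O)C(F)(F)F)C(F)(F)F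
Why: Bromine–lithium exchange, retro-Brook (1,3 O→C) silyl shift driven by the change from aryl anion to phenoxide, and O-triflation form the standard entry to Kobayashi-type aryne precursors.

Step 4
Reactants: 7 2',3',4'-trimethoxyacetophenone
Product: 8 ethyl 3-oxo-3-(2,3,4-trimethoxyphenyl)propanoate
Conditions: NaH (2.5 equiv), (EtO)2CO (3 equiv), toluene, 100 °C; then AcOH, 0 °C
Reagents that add atoms: diethyl carbonate, CCOC(=O)OCC
Why: Crossed Claisen condensation (C-ethoxycarbonylation of the methyl ketone enolate), pulled to completion by irreversible deprotonation of the β-keto ester.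

Step 5
Reactants: 8 ethyl 3-oxo-3-(2,3,4-trimethoxyphenyl)propanoate
Product: 9 ethyl (S)-3-hydroxy-3-(2,3,4-trimethoxyphenyl)propanoate
Conditions: RuCl[(S,S)-TsDPEN](p-cymene) (1 mol %), HCO2H–Et3N (5:2), 30 °C
Reagents that add atoms: none
Why: Noyori–Ikariya asymmetric transfer hydrogenation of an aroylacetate; the (S,S)-catalyst should deliver hydride to the Re face of the aryl ketone through the CH/π-organised six-membered transition state and so set the (S)-carbinol, the only stereocentre of the route.

Step 6
Reactants: 9 ethyl (S)-3-hydroxy-3-(2,3,4-trimethoxyphenyl)propanoate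
Product: 10 (S)-3-hydroxy-3-(2,3,4-trimethoxyphenyl)propanoic acid
Conditions: LiOH (2 equiv), THF–H2O (3:1), 0 °C; then cold 0.5 M HCl to pH 4
Reagents that add atoms: lithium hydroxide, [Li+].[OH-]
Why: Ester saponification (acyl–oxygen cleavage) at 0 °C leaves the benzylic C–O bond untouched, and the mild acidification avoids ionisation of the electron-rich benzylic alcohol.

Step 7
Reactants: 10 (S)-3-hydroxy-3-(2,3,4-trimethoxyphenyl)propanoic acid
Product: 12 (S)-4-(2,3,4-trimethoxyphenyl)oxetan-2-one, via mixed anhydride 11 (not isolated)
Conditions: PhSO2Cl (2 equiv), pyridine, 0–4 °C; cold neutral work-up, no acidic silica, used at once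
Reagents that add atoms: none
Why: β-Lactonisation by carboxyl activation (benzenesulfonyl chloride–pyridine method); the hydroxyl group closes 4-exo-trig on the mixed carboxylic–sulfonic anhydride, so the C–O bond at the stereocentre is not involved and the configuration is retained.

Step 8
Reactants: 6 3,5-dimethoxy-2-(trimethylsilyl)phenyl trifluoromethanesulfonate; 12 (S)-4-(2,3,4-trimethoxyphenyl)oxetan-2-one
Product: 16 (2S)-5,7-dimethoxy-2-(2,3,4-trimethoxyphenyl)chroman-4-one, via aryne 13 (not isolated), via alkoxide acyl fluoride 14 (not isolated), via aryl anion 15 (not isolated)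
Conditions: 12 (1.0 equiv), CsF (3 equiv), MeCN, 0 °C; 6 (1.5 equiv) added over 3 h, 0 → 23 °C; pH 7 phosphate buffer quench
Reagents that add atoms: none
Why: Proposed new method: the aryne is inserted into the acyl C–O bond of a β-lactone, a two-atom ring expansion (four- to six-membered) in which fluoride has two tasks, to release 3,5-dimethoxybenzyne 13 from 6 and, as a hard nucleophile, to open the strained lactone 12 reversibly at the acyl carbon to the β-alkoxide acyl fluoride 14; the alkoxide adds to the aryne and the ortho aryl anion 15 attacks the acyl fluoride, which gives 16 and returns fluoride. The closest known reaction types are the insertion of arynes into the N–C(O) bond of β-lactams (to 2,3-dihydroquinolin-4-ones) and the annulation of arynes with salicylate esters to xanthones (O-arylation, then attack of the aryl anion on the ester), and each elementary step (acyl–oxygen opening of β-lactones by hard nucleophiles, O-arylation of alkoxides by arynes, acylation of aryl anions by acyl fluorides) is known on its own. The one ring that closes, the pyranone ring, closes by 6-exo-trig acyl substitution at C4. No stereocentre is made: the benzylic C–O bond is never broken, so C4 (S) of 12 should become C2 (S) of 16 with retention. Regioselectivity at the unsymmetrical aryne is needed and is secured by the methoxy group next to the triple bond, which distorts and polarises it so that the alkoxide enters at the remote carbon (C8a) and the carbanion rests beside OMe (C4a, next to C5-OMe). Chemoselectivity for acyl attack over benzylic SN2 attack and α-deprotonation of 12 is needed and is favoured by the hardness of fluoride, by ring strain and by the poor orbital overlap for β-elimination in the planar four-ring enolate, while an alkoxide that adds to a second lactone only gives an ester that runs through the same arylation–acylation and sets the next alkoxide free.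

**Compound list**
1 | 3,5-dimethoxyphenol | COc1cc(O)cc(OC)c1 | starting material
2 | 2-bromo-3,5-dimethoxyphenol | COc1cc(O)c(Br)c(OC)c1 | intermediate
3 | (2-bromo-3,5-dimethoxyphenoxy)trimethylsilane | COc1cc(O[Si](C)(C)C)c(Br)c(OC)c1 | intermediate
4 | [2,4-dimethoxy-6-(trimethylsilyloxy)phenyl]lithium (not isolated) | COc1cc(O[Si](C)(C)C)c([Li])c(OC)c1 | intermediate
5 | lithium 3,5-dimethoxy-2-(trimethylsilyl)phenoxide (not isolated) | [Li+].COc1cc([O-])c([Si](C)(C)C)c(OC)c1 | intermediate
6 | 3,5-dimethoxy-2-(trimethylsilyl)phenyl trifluoromethanesulfonate | COc1cc(OS(=O)(=O)C(F)(F)F)c([Si](C)(C)C)c(OC)c1 | intermediate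
7 | 2',3',4'-trimethoxyacetophenone | CC(=O)c1ccc(OC)c(OC)c1OC | starting material
8 | ethyl 3-oxo-3-(2,3,4-trimethoxyphenyl)propanoate | CCOC(=O)CC(=O)c1ccc(OC)c(OC)c1OC | intermediate
9 | ethyl (S)-3-hydroxy-3-(2,3,4-trimethoxyphenyl)propanoate | O[C@H](c1ccc(OC)c(OC)c1OC)CC(=O)OCC | intermediate
10 | (S)-3-hydroxy-3-(2,3,4-trimethoxyphenyl)propanoic acid | O[C@H](c1ccc(OC)c(OC)c1OC)CC(=O)O | intermediate
11 | benzenesulfonic (S)-3-hydroxy-3-(2,3,4-trimethoxyphenyl)propanoic anhydride (not isolated) | O[C@H](c1ccc(OC)c(OC)c1OC)CC(=O)OS(=O)(=O)c1ccccc1 | intermediate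
12 | (S)-4-(2,3,4-trimethoxyphenyl)oxetan-2-one | O1[C@H](c2ccc(OC)c(OC)c2OC)CC1=O | intermediate
13 | 3,5-dimethoxybenzyne (1,2-didehydro-3,5-dimethoxybenzene, not isolated) | COC1=CC(OC)=CC#C1 | intermediate
14 | caesium (S)-3-fluoro-3-oxo-1-(2,3,4-trimethoxyphenyl)propan-1-olate (not isolated) | [Cs+].[O-][C@H](c1ccc(OC)c(OC)c1OC)CC(F)=O | intermediate
15 | caesium 2-{[(S)-3-fluoro-3-oxo-1-(2,3,4-trimethoxyphenyl)propyl]oxy}-4,6-dimethoxyphenyl anion (not isolated) | [Cs+].COc1cc(OC)[c-]c(O[C@H](c2ccc(OC)c(OC)c2OC)CC(F)=O)c1 | intermediate
16 | (2S)-5,7-dimethoxy-2-(2,3,4-trimethoxyphenyl)chroman-4-one | COc1cc(OC)c2c(c1)O[C@H](c1ccc(OC)c(OC)c1OC)CC2=O | target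

**Step count**
Total step count: 8.
Longest linear sequence: 5 steps (7 → 8 → 9 → 10 → 12 → 16). The three-step branch 1 → 6 joins in step 8.

**Steps most likely to fail**

First, step 8 (Proposed new method).
- Opening of the lactone by fluoride may be too slow compared with the decay of the aryne, so the aryne is lost to self-condensation or to the solvent.
- Fluoride may act as a base. The lactone would then open by elimination to the cinnamate, and the configuration would be lost through carboxylate–aryne chemistry.
- The product may lose configurational integrity by reversible retro-oxa-Michael opening in the basic medium.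

The fallback uses known chemistry, sets out from 8 and 2, and comes back at 16. Keto ester 8 would be reduced under the conditions of step 5 with the (R,R)-catalyst to ethyl (R)-3-hydroxy-3-(2,3,4-trimethoxyphenyl)propanoate F1. Mitsunobu etherification of this alcohol with bromophenol 2 (PPh3, DIAD, toluene, 0 °C) should proceed with inversion to ethyl (S)-3-(2-bromo-3,5-dimethoxyphenoxy)-3-(2,3,4-trimethoxyphenyl)propanoate F2. Bromine–lithium exchange (n-BuLi, THF, −100 °C) should give the aryllithium F3, which closes on the ester in a Parham cyclisation to 16. This uses the same aryl anion/acyl closure as step 8, but gives up the ring expansion.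

Second, step 7.
- Sulfonylation may occur at the benzylic hydroxyl group instead of the carboxyl group, followed by fragmentation with loss of carbon dioxide.
- The benzylic C–O bond of the electron-rich lactone may ionise during reaction or work-up, with loss of configuration or decarboxylation.

The fallback sets out from 9 and comes back at 12. The ester would be converted with Me2AlSPh (AlMe3, PhSH, CH2Cl2, 0 °C) into S-phenyl (S)-3-hydroxy-3-(2,3,4-trimethoxyphenyl)propanethioate F4. The ring would then be closed by thiophilic activation (Hg(OMs)2, Na2HPO4, MeCN, 23 °C). These conditions are buffered and contain no sulfonylating agent. They also leave the carbinol C–O bond untouched.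

Third, step 1.
- Positional selectivity between C2 and C4 may be poor.
- Over-bromination of the very electron-rich ring may occur.

The fallback sets out from 1 and comes back at 5.
- Carbamoylation (ClCONEt2, K2CO3, MeCN, reflux) gives 3,5-dimethoxyphenyl diethylcarbamate F5.
- Directed ortho-metalation (s-BuLi, TMEDA, THF, −78 °C) should take place between the carbamate and the methoxy group, where the two directing groups cooperate, to give the lithiated carbamate F6.
- TMSCl then gives 3,5-dimethoxy-2-(trimethylsilyl)phenyl diethylcarbamate F7.
- LiAlH4 (THF, then neutral work-up) frees 3,5-dimethoxy-2-(trimethylsilyl)phenol F8.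
- Deprotonation with n-BuLi gives phenoxide 5, which is triflated as in step 3 to give 6.

**Further compounds**
F1 | step 8 | ethyl (R)-3-hydroxy-3-(2,3,4-trimethoxyphenyl)propanoate | O[C@@H](c1ccc(OC)c(OC)c1OC)CC(=O)OCC
F2 | step 8 | ethyl (S)-3-(2-bromo-3,5-dimethoxyphenoxy)-3-(2,3,4-trimethoxyphenyl)propanoate | COc1cc(OC)c(Br)c(O[C@H](c2ccc(OC)c(OC)c2OC)CC(=O)OCC)c1
F3 | step 8 | ethyl (S)-3-(2-lithio-3,5-dimethoxyphenoxy)-3-(2,3,4-trimethoxyphenyl)propanoate | COc1cc(OC)c([Li])c(O[C@H](c2ccc(OC)c(OC)c2OC)CC(=O)OCC)c1
F4 | step 7 | S-phenyl (S)-3-hydroxy-3-(2,3,4-trimethoxyphenyl)propanethioate | O[C@H](c1ccc(OC)c(OC)c1OC)CC(=O)Sc1ccccc1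
F5 | step 1 | 3,5-dimethoxyphenyl diethylcarbamate | CCN(CC)C(=O)Oc1cc(OC)cc(OC)c1
F6 | step 1 | 2-lithio-3,5-dimethoxyphenyl diethylcarbamate | CCN(CC)C(=O)Oc1cc(OC)cc(OC)c1[Li]
F7 | step 1 | 3,5-dimethoxy-2-(trimethylsilyl)phenyl diethylcarbamate | CCN(CC)C(=O)Oc1cc(OC)cc(OC)c1[Si](C)(C)C
F8 | step 1 | 3,5-dimethoxy-2-(trimethylsilyl)phenol | COc1cc(O)c([Si](C)(C)C)c(OC)c1
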